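The benzene ring of the 2,3-dihydrobenzofuran is made last. Its substitution pattern (O1 on C7a, methoxy groups on C7 and C6, acetyl on C5, C3 on C3a, one hydrogen on C4) is read as a fully substituted pyridazine linked through O1–C2–C3 to a terminal alkyne. One thermolysis joins C3a to C7a and C4 to C5, closes the dihydrofuran ring, expels N2 and leaves the arene with both stereocentres untouched. The precursor 13 is a 3-acetyl-4,5-dimethoxypyridazine whose 6-oxygen carries a syn (3R,4R)-2-methylhex-1-en-5-yne-3,4-diol unit, silylated at the propargylic oxygen. It is assembled convergently from an alkoxyallylboration fragment and a chloropyridazine; desilylation and angeloylation follow.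

Key step: step 8

Remark: (−)-Ipc2BOMe is the reagent made from (+)-α-pinene. The first two methoxide displacements on tetrachloropyridazine are assumed to occur at C4 and C5, as is usual for perhalopyridazines.
Remark: the propargylic oxygen carries triisopropylsilyl so that it cannot migrate to the neighbouring alkoxide during etherification. The acetyl group is carried as its 1-ethoxyvinyl ether until that etherification is over.

Step 1
Reactants: 1 2-methylprop-2-en-1-ol
Product: 2 3-(methoxymethoxy)-2-methylprop-1-ene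
Conditions: MOMCl, i-Pr2NEt, CH2Cl2, 0 °C → rt
Reagents that add atoms: chloromethyl methyl ether, COCCl
Why: Base-mediated O-alkylation of a primary allylic alcohol with an α-chloro ether (MOM ether formation) is routine and installs the acetal oxygen that later directs the allylic lithiation.

Step 2
Reactants: 2 3-(methoxymethoxy)-2-methylprop-1-ene; 3 3-(trimethylsilyl)prop-2-ynal
Product: 6 (3R,4R)-4-(methoxymethoxy)-5-methylhex-5-en-1-yn-3-ol, via (Z)-alkoxyallylborane 4 (not isolated), via C-silylated carbinol 5 (not isolated)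
Conditions: s-BuLi, THF, −78 °C; (−)-Ipc2BOMe; BF3·OEt2; then 3, −78 °C; NaOH, H2O2, 0 °C → rt; then K2CO3, MeOH, rt
Reagents that add atoms: none
Why: In this Brown (Z)-γ-alkoxyallylboration the oxygen-directed lithiation at the OCH2 group gives the chelated (Z)-alkoxyallyl anion, boron is taken up at the CH2 terminus, and the chair Zimmerman–Traxler transition state with the alkynyl group equatorial translates the (Z)-geometry into the syn relationship while the isopinocampheyl groups from (+)-α-pinene direct attack to the si face of the aldehyde, so that both new stereocentres should be set as R, after which alkaline peroxide cleaves the borinate and methanolic K2CO3 removes the alkynyl silane.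

Step 3
Reactants: 6 (3R,4R)-4-(methoxymethoxy)-5-methylhex-5-en-1-yn-3-ol
Product: 7 triisopropyl{[(3R,4R)-4-(methoxymethoxy)-5-methylhex-5-en-1-yn-3-yl]oxy}silane
Conditions: TIPSOTf, 2,6-lutidine, CH2Cl2, −78 → 0 °C
Reagents that add atoms: triisopropylsilyl trifluoromethanesulfonate, CC(C)[Si](OS(=O)(=O)C(F)(F)F)(C(C)C)C(C)C
Why: Silyl triflate silylation with 2,6-lutidine protects the hindered propargylic alcohol, and the triisopropylsilyl group is chosen because it resists 1,2-oxygen-to-oxygen migration when the neighbouring alkoxide is formed in step 7 and withstands the thermolysis of step 8.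

Step 4
Reactants: 7 triisopropyl{[(3R,4R)-4-(methoxymethoxy)-5-methylhex-5-en-1-yn-3-yl]oxy}silane
Product: 8 (3R,4R)-2-methyl-4-[(triisopropylsilyl)oxy]hex-1-en-5-yn-3-ol
Conditions: Me2BBr, CH2Cl2, −78 °C; NaHCO3, THF/H2O, −78 °C → rt
Reagents that add atoms: none
Why: Bromodimethylborane cleaves the MOM acetal at low temperature through the bromomethyl ether, which is hydrolysed on bicarbonate work-up, a Lewis-acid acetal cleavage that should leave the silyl ether, the alkene and the alkyne untouched and does not break the carbinol C–O bond.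

Step 5
Reactants: 9 3,4,5,6-tetrachloropyridazine
Product: 10 3,6-dichloro-4,5-dimethoxypyridazine
Conditions: NaOMe (2 equiv), MeOH, 0 °C → rt
Reagents that add atoms: sodium methoxide, C[O-].[Na+]
Why: Twofold nucleophilic aromatic substitution (SNAr) occurs first at C4 and C5 of a perhalopyridazine, the positions para to a ring nitrogen, so that two equivalents of methoxide should give the symmetrical 4,5-dimethoxy-3,6-dichloride.

Step 6
Reactants: 10 3,6-dichloro-4,5-dimethoxypyridazine
Product: 11 3-chloro-6-(1-ethoxyethenyl)-4,5-dimethoxypyridazine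
Conditions: Bu3Sn–C(OEt)=CH2 (1 equiv), PdCl2(PPh3)2 (5 mol%), toluene, 100 °C; non-acidic work-up
Reagents that add atoms: tributyl(1-ethoxyethenyl)stannane, CCCC[Sn](CCCC)(CCCC)C(=C)OCC
Why: Stille coupling of an α-alkoxyvinylstannane with a chlorodiazine installs the acetyl group in masked form, and since both chlorides are equivalent and the first coupling replaces an electron-withdrawing chloride by a donor-substituted vinyl group, one equivalent of stannane should stop at mono-coupling.

Step 7
Reactants: 8 (3R,4R)-2-methyl-4-[(triisopropylsilyl)oxy]hex-1-en-5-yn-3-ol; 11 3-chloro-6-(1-ethoxyethenyl)-4,5-dimethoxypyridazine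
Product: 13 1-[4,5-dimethoxy-6-({(3R,4R)-2-methyl-4-[(triisopropylsilyl)oxy]hex-1-en-5-yn-3-yl}oxy)pyridazin-3-yl]ethanone, via enol ether 12 (not isolated)
Conditions: NaH, THF/DMF, 0 → 45 °C; then 1 M HCl, THF, rt
Reagents that add atoms: water, O
Why: SNAr etherification of a 3-chloropyridazine (chloride next to ring nitrogen) by the sodium alkoxide of 8 retains the carbinol C–O bond and hence the configuration, the ketone being kept as its non-enolisable enol ether while the alkoxide is present and released by acid hydrolysis of the enol ether in the work-up.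

Step 8
Reactants: 13 1-[4,5-dimethoxy-6-({(3R,4R)-2-methyl-4-[(triisopropylsilyl)oxy]hex-1-en-5-yn-3-yl}oxy)pyridazin-3-yl]ethanone
Product: 15 1-[(2R,3R)-6,7-dimethoxy-2-(prop-1-en-2-yl)-3-[(triisopropylsilyl)oxy]-2,3-dihydro-1-benzofuran-5-yl]ethanone, via bridged diazabicyclooctatriene 14 (not isolated)
Conditions: 1,2-dichlorobenzene (0.01 M, degassed), BHT (cat.), 165 °C, sealed tube
Reagents that add atoms: none
Why: The terminal alkyne (2π) adds across C3 and C6 of the acetyl-activated 1,2-diazine (4π, inverse electron demand) to give the bridged 2,3-diazabicyclo[2.2.2]octatriene 14, which loses N2 by retro-[4+2] and is thereby aromatic without any oxidation or elimination step. The closest known reaction type is the thermal intramolecular pyridazine–alkyne Diels–Alder/cycloreversion of 3-(but-3-ynyloxy)pyridazines to 2,3-dihydrobenzofurans. The dihydrofuran ring closes as the tether ring of the cycloaddition (the three-atom O–C–C link can only span C6 and the inner alkyne carbon, giving the fused five-membered ring), and the benzene ring is closed by the bond pair C3a–C7a/C4–C5 followed by extrusion of the N=N bridge. No stereocentre is created: C2 and C3 are sp3 spectators that meet neither acid nor base, and the two bridgehead centres of 14 vanish on aromatisation, so either face of approach converges on 15. Regiochemistry is fixed by the tether, so the selectivity required is chemoselectivity over the [3,3] oxygen-to-nitrogen allyl shift of the allylic pyridazinyl ether. The acetyl group para to the ether oxygen lowers the diazine LUMO, the two tether substituents (isopropenyl and the bulky silyloxy group) bias the chain towards the reactive rotamer, the alkyne terminus is unhindered, and the reaction is run dilute at the lowest temperature that gives conversion.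

Step 9
Reactants: 15 1-[(2R,3R)-6,7-dimethoxy-2-(prop-1-en-2-yl)-3-[(triisopropylsilyl)oxy]-2,3-dihydro-1-benzofuran-5-yl]ethanone
Product: 16 1-[(2R,3R)-3-hydroxy-6,7-dimethoxy-2-(prop-1-en-2-yl)-2,3-dihydro-1-benzofuran-5-yl]ethanone
Conditions: TBAF, AcOH, THF, 0 °C → rt
Reagents that add atoms: none
Why: Fluoride cleavage of the silicon–oxygen bond, buffered with acetic acid so that the enolisable ketone and the benzylic cis-alcohol never meet a free alkoxide, leaves both stereocentres untouched.

Step 10
Reactants: 16 1-[(2R,3R)-3-hydroxy-6,7-dimethoxy-2-(prop-1-en-2-yl)-2,3-dihydro-1-benzofuran-5-yl]ethanone; 17 angelic acid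
Product: 19 (2R,3R)-5-acetyl-6,7-dimethoxy-2-(prop-1-en-2-yl)-2,3-dihydro-1-benzofuran-3-yl (2Z)-2-methylbut-2-enoate, via mixed anhydride 18 (not isolated)
Conditions: 17, 2,4,6-trichlorobenzoyl chloride, Et3N, toluene, rt; then 16, 75 °C
Reagents that add atoms: none
Why: Yamaguchi esterification through the mixed 2,4,6-trichlorobenzoic anhydride, run without DMAP, is the established way to acylate a hindered secondary alcohol with angelic acid without Z-to-E isomerisation to the tiglate, the alcohol attacking the unhindered angeloyl carbonyl with retention at C3.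

Compound list
1 | 2-methylprop-2-en-1-ol | C=C(C)CO | starting material
2 | 3-(methoxymethoxy)-2-methylprop-1-ene | C=C(C)COCOC | intermediate
3 | 3-(trimethylsilyl)prop-2-ynal | C[Si](C)(C)C#CC=O | starting material
4 | [(2Z)-3-(methoxymethoxy)-2-methylprop-2-en-1-yl]bis(isopinocampheyl)borane, isopinocampheyl groups from (+)-α-pinene | COCO/C=C(/C)CB([C@@H]1C[C@@H]2C[C@@H](C2(C)C)[C@H]1C)[C@@H]1C[C@@H]2C[C@@H](C2(C)C)[C@H]1C | intermediate (not isolated)
5 | (3R,4R)-4-(methoxymethoxy)-5-methyl-1-(trimethylsilyl)hex-5-en-1-yn-3-ol | C=C(C)[C@@H](OCOC)[C@H](O)C#C[Si](C)(C)C | intermediate (not isolated)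
6 | (3R,4R)-4-(methoxymethoxy)-5-methylhex-5-en-1-yn-3-ol (free OH on the propargylic carbon) | C=C(C)[C@@H](OCOC)[C@H](O)C#C | intermediate
7 | triisopropyl{[(3R,4R)-4-(methoxymethoxy)-5-methylhex-5-en-1-yn-3-yl]oxy}silane | C=C(C)[C@@H](OCOC)[C@H](O[Si](C(C)C)(C(C)C)C(C)C)C#C | intermediate
8 | (3R,4R)-2-methyl-4-[(triisopropylsilyl)oxy]hex-1-en-5-yn-3-ol (free OH on the allylic carbon) | C=C(C)[C@@H](O)[C@H](O[Si](C(C)C)(C(C)C)C(C)C)C#C | intermediate
9 | 3,4,5,6-tetrachloropyridazine | Clc1nnc(Cl)c(Cl)c1Cl | starting material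
10 | 3,6-dichloro-4,5-dimethoxypyridazine | COc1c(Cl)nnc(Cl)c1OC | intermediate
11 | 3-chloro-6-(1-ethoxyethenyl)-4,5-dimethoxypyridazine | CCOC(=C)c1nnc(Cl)c(OC)c1OC | intermediate
12 | 3-(1-ethoxyethenyl)-4,5-dimethoxy-6-({(3R,4R)-2-methyl-4-[(triisopropylsilyl)oxy]hex-1-en-5-yn-3-yl}oxy)pyridazine | C=C(C)[C@@H](Oc1nnc(C(=C)OCC)c(OC)c1OC)[C@H](O[Si](C(C)C)(C(C)C)C(C)C)C#C | intermediate (not isolated)
13 | 1-[4,5-dimethoxy-6-({(3R,4R)-2-methyl-4-[(triisopropylsilyl)oxy]hex-1-en-5-yn-3-yl}oxy)pyridazin-3-yl]ethanone | C=C(C)[C@@H](Oc1nnc(C(C)=O)c(OC)c1OC)[C@H](O[Si](C(C)C)(C(C)C)C(C)C)C#C | intermediate (key-step precursor)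
14 | bridged 2,3-diazabicyclo[2.2.2]octa-2,5,7-triene cycloadduct of 13 (alkyne across pyridazine C3/C6, dihydrofuran ring closed; one bridgehead pair drawn, the other converges likewise) | C=C(C)[C@H]1O[C@]23N=N[C@](C(C)=O)(C=C2[C@H]1O[Si](C(C)C)(C(C)C)C(C)C)C(OC)=C3OC | intermediate (not isolated)
15 | 1-[(2R,3R)-6,7-dimethoxy-2-(prop-1-en-2-yl)-3-[(triisopropylsilyl)oxy]-2,3-dihydro-1-benzofuran-5-yl]ethanone | C=C(C)[C@H]1Oc2c(cc(C(C)=O)c(OC)c2OC)[C@H]1O[Si](C(C)C)(C(C)C)C(C)C | intermediate (key-step product)
16 | 1-[(2R,3R)-3-hydroxy-6,7-dimethoxy-2-(prop-1-en-2-yl)-2,3-dihydro-1-benzofuran-5-yl]ethanone | C=C(C)[C@H]1Oc2c(cc(C(C)=O)c(OC)c2OC)[C@H]1O | intermediate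
17 | angelic acid, (2Z)-2-methylbut-2-enoic acid | C/C=C(/C)C(=O)O | starting material
18 | (2Z)-2-methylbut-2-enoic 2,4,6-trichlorobenzoic anhydride | C/C=C(/C)C(=O)OC(=O)c1c(Cl)cc(Cl)cc1Cl | intermediate (not isolated)
19 | (2R,3R)-5-acetyl-6,7-dimethoxy-2-(prop-1-en-2-yl)-2,3-dihydro-1-benzofuran-3-yl (2Z)-2-methylbut-2-enoate | C=C(C)[C@H]1Oc2c(cc(C(C)=O)c(OC)c2OC)[C@H]1OC(=O)/C(C)=C\C | target

Total step count: 10
Longest linear sequence: 8 steps (1, 2, 3, 4, 7, 8, 9, 10)

Steps most likely to fail

Step 8. The [3,3] oxygen-to-nitrogen allyl shift of the allylic pyridazinyl ether, or unselective decomposition, may outrun the cycloaddition at the temperature it needs. The fallback sets out from 13 and comes back at 15; it masks the alkene so that no allylic C–O bond is present during thermolysis. Dihydroxylation of the isopropenyl group of 13 (OsO4 cat., NMO, acetone/H2O; the alkyne is inert) should give the 1,2-diol F1 as both epimers at the new carbinol carbon. It is protected as the acetonide F2 (2,2-dimethoxypropane, PPTS). Thermolysis under the conditions of step 8 should give the cycloadduct acetonide F3. Aqueous acetic acid releases the cycloadduct diol F4, thiocarbonyldiimidazole converts it into the cyclic thionocarbonate F5, and Corey–Winter olefination (1,3-dimethyl-2-phenyl-1,3,2-diazaphospholidine, THF, 40 °C) restores the isopropenyl group to give 15.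

Step 2. Lithiation may occur at the allylic methyl group instead of the OCH2 group, the lithiated ether may undergo Wittig rearrangement, or facial and syn selectivity may erode with the 2-methyl-substituted reagent. The fallback sets out from 3 and comes back at 8; it is an auxiliary-controlled Evans syn glycolate aldol route. The glycolate imide F6, made from (S)-4-benzyloxazolidin-2-one and (4-methoxybenzyloxy)acetyl chloride, is enolised (Bu2BOTf, Et3N, CH2Cl2, −78 °C) and added to 3 to give the syn aldol adduct F7. AlMe3 and MeNH(OMe)·HCl give the Weinreb amide F8, and TIPSOTf with 2,6-lutidine gives the silyl ether F9. MeMgBr then gives the methyl ketone F10. Non-basic Takai–Lombardo methylenation (Zn, CH2Br2, TiCl4) gives the alkene F11, K2CO3 in MeOH frees the terminal alkyne F12, and DDQ removes the 4-methoxybenzyl ether to give 8.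

Step 7. Displacement by the hindered secondary alkoxide at the weakly activated chloride may be slow, so that alkoxy exchange at the methoxy-bearing C4/C5 positions or silyl migration competes on prolonged warming. The fallback sets out from 11 (with 8) and comes back at 13. Hydrolysis of 11 (1 M HCl, THF) gives the acetyl chloropyridazine F13, whose chloride is para to the acyl group. It should be displaced by the sodium alkoxide of 8 at low temperature (NaH, THF, −40 °C, F13 in excess to offset reversible enolisation), giving 13 directly.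

Further compounds
F1 | step 8 | 1,2-diol from dihydroxylation of the isopropenyl group of 13 (both epimers at the new carbinol carbon) | CC(O)(CO)[C@@H](Oc1nnc(C(C)=O)c(OC)c1OC)[C@H](O[Si](C(C)C)(C(C)C)C(C)C)C#C
F2 | step 8 | acetonide of F1 | CC1(COC(C)(C)O1)[C@@H](Oc1nnc(C(C)=O)c(OC)c1OC)[C@H](O[Si](C(C)C)(C(C)C)C(C)C)C#C
F3 | step 8 | 1-[(2S,3R)-6,7-dimethoxy-3-[(triisopropylsilyl)oxy]-2-(2,2,4-trimethyl-1,3-dioxolan-4-yl)-2,3-dihydro-1-benzofuran-5-yl]ethanone | CC1(COC(C)(C)O1)[C@H]1Oc2c(cc(C(C)=O)c(OC)c2OC)[C@H]1O[Si](C(C)C)(C(C)C)C(C)C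
F4 | step 8 | 1-[(2S,3R)-2-(1,2-dihydroxypropan-2-yl)-6,7-dimethoxy-3-[(triisopropylsilyl)oxy]-2,3-dihydro-1-benzofuran-5-yl]ethanone | CC(O)(CO)[C@H]1Oc2c(cc(C(C)=O)c(OC)c2OC)[C@H]1O[Si](C(C)C)(C(C)C)C(C)C
F5 | step 8 | cyclic thionocarbonate of F4 | CC1(COC(=S)O1)[C@H]1Oc2c(cc(C(C)=O)c(OC)c2OC)[C@H]1O[Si](C(C)C)(C(C)C)C(C)C
F6 | step 2 | (S)-4-benzyl-3-{[(4-methoxybenzyl)oxy]acetyl}-1,3-oxazolidin-2-one | O=C1OC[C@H](Cc2ccccc2)N1C(=O)COCc1ccc(OC)cc1
F7 | step 2 | syn aldol adduct of F6 and 3 (α-(4-methoxybenzyl)oxy, β-hydroxy, both centres as in 8) | O=C1OC[C@H](Cc2ccccc2)N1C(=O)[C@@H](OCc1ccc(OC)cc1)[C@H](O)C#C[Si](C)(C)C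
F8 | step 2 | N-methoxy-N-methyl amide of the aldol acid (free β-hydroxy) | CON(C)C(=O)[C@@H](OCc1ccc(OC)cc1)[C@H](O)C#C[Si](C)(C)C
F9 | step 2 | triisopropylsilyl ether of F8 | CON(C)C(=O)[C@@H](OCc1ccc(OC)cc1)[C@H](O[Si](C(C)C)(C(C)C)C(C)C)C#C[Si](C)(C)C
F10 | step 2 | methyl ketone from F9 | CC(=O)[C@@H](OCc1ccc(OC)cc1)[C@H](O[Si](C(C)C)(C(C)C)C(C)C)C#C[Si](C)(C)C
F11 | step 2 | isopropenyl compound from methylenation of F10 | C=C(C)[C@@H](OCc1ccc(OC)cc1)[C@H](O[Si](C(C)C)(C(C)C)C(C)C)C#C[Si](C)(C)C
F12 | step 2 | C-desilylated 4-methoxybenzyl ether of 8 | C=C(C)[C@@H](OCc1ccc(OC)cc1)[C@H](O[Si](C(C)C)(C(C)C)C(C)C)C#C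
F13 | step 7 | 1-(6-chloro-4,5-dimethoxypyridazin-3-yl)ethanone | CC(=O)c1nnc(Cl)c(OC)c1OC
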